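In each of these stirred vessels the intermediate has two ways out, coupling with the partner or pairing with itself, and the target share turns on how fast the intermediate is made against a crossing rate.

| setting | summer | winter | dawn | midnight | autumn |
|---|---|---|---|---|---|
| substrate | 0.10 M (fed, over 25 min) | 0.10 M | 0.10 M (in portions, 2, over 25 min) | 0.10 M | 0.10 M |
| partner | 0.800 equiv | 0.800 equiv | 0.800 equiv | 0.800 equiv (fed, over 25 min) | 0.800 equiv (fed, over 6.0 min) |
| time | 30 min | 30 min | 30 min | 30 min | 30 min |
| remark | all else is in the flask from the start; the feed brings no volume worth counting | everything together at the start | first portion at the start, last at 25 min | all else is in the flask from the start; the feed brings no volume worth counting | all else is in the flask from the start; the feed brings no volume worth counting |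

    substrate → intermediate (k1 = 4.2 × 10⁻⁴ s⁻¹)
    partner + intermediate → target (k2 = 0.025 M⁻¹ s⁻¹)
    target ⇌ isomer of the product (K3 = 2.2, k3 = 9.3 × 10⁻⁴ s⁻¹)
    2 intermediate → homo product (k4 = 0.0095 M⁻¹ s⁻¹)

- percent here means substrate units held: one homo product counts as two
- two of one species on the left: rate k times its square, two consumed each time
- run time (summer): 30 min

- which flask leads in share of target in target plus homo product ("all alike" within 1.5 percentage points) (summer / winter / dawn / midnight / autumn / all alike)
- share of target in target plus homo product at the end, summer
- share of target in target plus homo product at the end, winter
- share of target in target plus homo product at the end, dawn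
- share of target in target plus homo product at the end, midnight
- share of target in target plus homo product at the end, autumn

Let R be the rate at which substrate makes intermediate, P the partner concentration, c the coupling constant and h the homo constant. The half-life of the intermediate by coupling with the charged partner is 5.78 min, shorter than the run, so I let it rest at R/(c·P). Substrate lost to homo product per unit coupled is then R/R×, the load, where

R× = (c·P)²/(2·h) = 0.0126 M min⁻¹

I call R× the crossing rate, the making rate at which, with the intermediate taken to rest at R/(c·P) as above, the homo way reckons level with coupling. It is a scale for small loads, since that rest ignores the homo way out. The load itself, homo against coupled substrate, is an inverted selectivity factor.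

My reckoning runs on rates. At the start of a full charge R is 0.00252 M min⁻¹, a load of 0.199. The decay of substrate slows this over the feed time by a mean factor 0.742. Dawn's portions multiply that by 0.500, while summer's steady feed replaces it with 0.410. Target also leaks to the isomer, and for even coupling over the run a fraction 0.570 of what is coupled stays target. So

share = f/(f + load)

This gives 87.5 % for summer, 79.4 % for winter, 88.5 % for dawn and 79.4 % for autumn, which I treat as winter. Midnight, with partner held at half its charge, stands above 49.1 %. My leader is dawn.

The forecast names dawn, with 87.1 % for summer, 78.4 % for winter, 88.8 % for dawn, 66.8 % for midnight and 77.8 % for autumn, on the ground that “Late substrate gives little conversion but keeps intermediate low.” Its midnight is far above my bound.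

The simulation gives dawn: 87.1 % for summer, 78.2 % for winter, 88.7 % for dawn, 66.5 % for midnight and 77.4 % for autumn.

In dawn at 30.0 min, R is 0.00170 M min⁻¹, slower than the 0.00715 M min⁻¹ to which the crossing rate has come with the partner left. Yet the intermediate is still made 1.49 times faster than it is used up, and the target 2.14 times. Dawn's lead over summer is 1.6 percentage points, and flasks within 1.5 points count as equal, so a run need only bring that lead under the margin for the forecast's dawn to fail; dawn's share has moved 5 points at 0.623 equiv or 1.14 equiv of partner.

At 0.40 M of substrate on dawn's recipe, R grows with the charge and R× with its square, so the share comes to 96.9 % by hand. The computed result is 95.2 %.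

(The constants used here stand for no real mixture; the rest is arithmetic.)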